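## Analysis of the target

The target (23) is a diaryl ether with no stereocentre. Ring A is a 2,4-dihydroxy-6-pentylphenoxy unit. Ring B is a benzoic acid (carboxyl on C1) that carries this aryloxy group at C2, a methoxy group at C4 and a pentanoyl chain at C6. Ring B is thus 1,2,3,5-tetrasubstituted, and its hard part is the contiguous run C2 (oxygen), C1 (carboxyl), C6 (acyl): two different carbonyl carbons sit side by side, and C6 is meta to both oxygen donors of ring B, so electrophilic acylation cannot reach it. The ether oxygen is flanked by the C1 carboxyl on ring B and by a hydroxyl and the pentyl chain on ring A, so the diaryl ether is best made before ring B is fully substituted. Ring A is a 1,2,4-trioxygenated benzene, electron-rich and open to oxidants and electrophiles. The ortho-acylbenzoic acid can close to its hydroxylactone tautomer, and the C1 carboxyl and the ring A 2-hydroxyl are placed for a seven-membered lactone under dehydrating conditions. Only the C4 oxygen of ring B is methylated, so the two ring A oxygens need a protecting group that leaves without touching the methyl ether, the ketone or the acid. The strategy rests on the C2–C1–C6 triad: two carbon substituents on adjacent carbons next to an oxygen-bearing carbon is the pattern left when a carbon nucleophile and a carbon electrophile add across a C1–C6 aryne polarised by the C2 aryloxy group.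

## Retrosynthetic reasoning

**Target 23 from keto acid 22.** The two O–benzyl bonds on ring A are cut last. Benzyl ethers survive the bases, peracid and organometallic reagents of the route, and a boron Lewis acid with a cation scavenger removes them while the C4 methyl ether stays. The forward step must keep the liberated benzyl cations off ring A.

**Keto acid 22 from dithianyl acid 21.** The C6 ketone is traced back to a 1,3-dithiane. The masking is not an extra protecting-group step: the dithiane is the form in which the acyl carbon arrives as a nucleophile. The forward hydrolysis has to work at a carbon wedged between ring B and the C1 carboxyl.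

**Dithianyl acid 21 from iodoaryl sulfonate 12, 2-butyl-1,3-dithiane 15 and carbon dioxide 16.** Both carbon–carbon bonds of the triad are cut at once, C6–C(acyl) and C1–C(carboxyl). Cutting here removes the whole regiochemical problem of ring B in one operation and leaves a ring with only oxygen and halogen substituents. The forward reaction must release the C1–C6 aryne from 12, add the lithiated form of 15 at C6 only, and trap the C1 aryl anion with 16. The C2 aryloxy group decides the orientation, by induction and by shielding C1.

**Dithiane 15 from pentanal 13 and propane-1,3-dithiol 14.** The two C–S bonds are cut, which is a plain thioacetalisation of the five-carbon aldehyde.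

**Sulfonate 12 from iodophenol 11, and 11 from phenol 10.** The S–O bond and then the C6–I bond are cut. The phenoxide of 10 has its para position filled by the methoxy group and one ortho position filled by the aryloxy group, so only C6 is open. The iodination has to run through the phenoxide with a mild iodine source. A neutral iodonium donor would find the trialkoxy ring A, and C5 of ring B, more reactive than C6.

**Phenol 10 from aldehyde 8.** The C1–O bond is traced to a C1–formyl group by a peracid oxidation of the Baeyer–Villiger (Dakin) type. The formyl group has done its work as activator for the ether formation and is then exchanged for the oxygen that becomes the sulfonate leaving group.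

**Aldehyde 8 from phenol 6 and 2-fluoro-4-methoxybenzaldehyde 7.** The C2–O bond of the diaryl ether is cut. On the ring B side the partner has only a hydrogen at C3 and a formyl group at C1, so the hindered ring A phenoxide meets an activated, uncrowded fluoroarene. Addition–elimination ortho to the formyl group is the forward reaction.

**Phenol 6 from aldehyde 4, dihydroxyaldehyde 3 and olivetol 1.** The ring A C–O bond is again traced to a formyl group. Formylation of 1 at the carbon para to one hydroxyl and next to the pentyl chain, benzylation, and the same peracid oxidation give the 1,2,4-trioxygenated pattern with the pentyl group in place.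

## Alternatives that were turned down

**Alternative 1: ring A by Michael–Claisen annulation.** Ring A is cut at C1'–C6' and C2'–C3', which leads to the aryloxymalonate A2 and the ynone A3. With excess NaOMe the malonate carbon of A2 would add to the pentyl-bearing alkyne carbon of A3. The methyl ketone enolate would then close the six-membered ring onto one ester and give the racemic cyclohexenedione A1. Hydrolysis and loss of the remaining ester carbon would aromatise A1 to 23.
- For: ring A appears with both hydroxyls free and the pentyl group placed, without protecting groups. The diaryl ether comes from a simple O-alkylation, not from coupling a hindered phenol. A1 is only one or two operations from 23. On these points it is stronger than the chosen route.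
- Against: A2 already contains the whole ring B triad plus a fourth contiguous oxygen, so the hardest part of the target is untouched. A tertiary, oxygen-bearing malonate anion must form a quaternary carbon by conjugate addition. The enolisable pentanoyl ketone and the carboxylate of ring B sit in hot alkoxide, where aldol chemistry and retro-Claisen opening of the new 1,3-diketone can compete.
- Comparison: the chosen strategy pays with two benzyl groups. In return it solves the ring B triad from a commercial fluoroaldehyde and keeps the ketone masked until the end.

**Alternative 2: ring B and lactone by ruthenium [2+2+2] cycloaddition.** Ring B is cut at C2–C3, C4–C5 and C6–C1, which leads to the ester-tethered diyne A5 and the alkoxyalkyne A6. Cp*RuCl(cod), a complex of divalent ruthenium, would join the two tethered alkynes to a metallacycle and insert A6. This closes ring B and the five-membered lactone together and gives the racemic phthalide A4.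
- For: all four ring B substituents are placed in one catalytic, neutral step. The tether fixes three of them, and no strong base or organolithium is needed. In convergence on ring B and in mildness it is at least as strong as the aryne route.
- Against: A5 is an ynol ether of a hindered phenol joined to an ynoate, a fragile compound whose preparation is a project of its own. A6 is volatile and labile. The orientation of A6 depends on a catalyst preference, not on the substrate. A4 is at the wrong oxidation level: its lactone carbon is a stereocentre made only to be destroyed, and lactone opening and oxidation to the ketone must follow before debenzylation.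
- Comparison: the chosen strategy delivers the ketone and acid oxidation levels directly, from stable aromatic starting materials, in fewer steps.

**Alternative 3: ring A by cyclobutenone–siloxyalkyne benzannulation.** Ring A is cut at C2'–C3', C4'–C5' and C1'–C2', which leads to the racemic cyclobutenone A8 and the siloxyalkyne A9. Heating would open A8 to a vinylketene, which adds A9 by [2+2] cycloaddition. The new cyclobutenone opens again, a 6π closure follows, and tautomerisation gives phenol A7 with a free 2'-hydroxyl and a silyl ether at C4'.
- For: the step is thermal, needs no reagent, and its regiochemistry follows from the mechanism. The two ring A oxygens come out differentiated. Here it is stronger than the chosen route, which unveils both hydroxyls together.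
- Against: A8 must be made by attaching a cyclobutenone to a hindered ring B phenol that again carries the complete triad, so ring B is still unsolved. A9 is moisture-sensitive and must be prepared. After the annulation a silyl ether and a di-ortho-substituted methyl ester remain to be cleaved.
- Comparison: the chosen strategy is much shorter from commercial arenes and puts its single uncertain step on the one structural problem that all three alternatives leave open.

Key step: step 9

Remark: the target is drawn as the open keto acid; an ortho-acylbenzoic acid is expected to equilibrate with its cyclic hydroxylactone tautomer, and the two are treated as the same compound.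

## Route

Step 1
Reactants: 1 olivetol (5-pentylbenzene-1,3-diol)
Product: 3 2,4-dihydroxy-6-pentylbenzaldehyde, via iminium chloride 2 (not isolated)
Conditions: POCl3, DMF, 0 °C to rt; then H2O, 50 °C
Reagents that add atoms: N,N-dimethylformamide, CN(C)C=O; water, O
Why: Vilsmeier–Haack formylation; the chloroiminium ion should attack the ring carbon para to one hydroxyl and ortho to the other, next to the pentyl chain, and water hydrolyses iminium salt 2 to the aldehyde.

Step 2
Reactants: 3 2,4-dihydroxy-6-pentylbenzaldehyde
Product: 4 2,4-bis(benzyloxy)-6-pentylbenzaldehyde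
Conditions: BnBr, K2CO3, DMF, 60 °C
Reagents that add atoms: benzyl bromide, BrCc1ccccc1
Why: Williamson ether synthesis on both phenoxides; warm DMF is used because the hydroxyl hydrogen-bonded to the formyl group is the slower one.

Step 3
Reactants: 4 2,4-bis(benzyloxy)-6-pentylbenzaldehyde
Product: 6 2,4-bis(benzyloxy)-6-pentylphenol, via aryl formate 5 (not isolated)
Conditions: mCPBA, CH2Cl2, 0 °C to rt; aq. NaHCO3 wash; then K2CO3 (cat.), MeOH, rt
Reagents that add atoms: 3-chloroperoxybenzoic acid, OOC(=O)c1cccc(Cl)c1
Why: Baeyer–Villiger (Dakin-type) oxidation; the electron-rich aryl group with ortho and para alkoxy donors migrates in the Criegee intermediate to give formate 5, which methanolysis cleaves to the phenol.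

Step 4
Reactants: 6 2,4-bis(benzyloxy)-6-pentylphenol; 7 2-fluoro-4-methoxybenzaldehyde
Product: 8 2-[2,4-bis(benzyloxy)-6-pentylphenoxy]-4-methoxybenzaldehyde
Conditions: Cs2CO3, DMSO, 110 °C, argon
Reagents that add atoms: none
Why: nucleophilic aromatic substitution by addition–elimination; the fluoride is ortho to the formyl group, which stabilises the Meisenheimer intermediate, and the caesium phenoxide of 6 is hindered but strongly nucleophilic.

Step 5
Reactants: 8 2-[2,4-bis(benzyloxy)-6-pentylphenoxy]-4-methoxybenzaldehyde
Product: 10 2-[2,4-bis(benzyloxy)-6-pentylphenoxy]-4-methoxyphenol, via aryl formate 9 (not isolated)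
Conditions: mCPBA, CH2Cl2, 0 °C to rt; aq. NaHCO3 wash; then K2CO3 (cat.), MeOH, rt
Reagents that add atoms: 3-chloroperoxybenzoic acid, OOC(=O)c1cccc(Cl)c1
Why: Baeyer–Villiger (Dakin-type) oxidation; the ortho aryloxy and para methoxy groups make the ring B aryl group the migrating one, and the formate 9 is cleaved by methanolysis.

Step 6
Reactants: 10 2-[2,4-bis(benzyloxy)-6-pentylphenoxy]-4-methoxyphenol
Product: 11 2-[2,4-bis(benzyloxy)-6-pentylphenoxy]-6-iodo-4-methoxyphenol
Conditions: I2, NaHCO3, THF/H2O, 0 °C to rt
Reagents that add atoms: iodine, II
Why: electrophilic aromatic iodination through the phenoxide; I2 under bicarbonate reacts only with the phenoxide ring, whose para position (methoxy) and one ortho position (aryloxy) are blocked, so iodine should enter at C6 alone. The neutral trialkoxy ring A does not react with unactivated I2, which is why no N-iodo imide or acid activator is used.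

Step 7
Reactants: 11 2-[2,4-bis(benzyloxy)-6-pentylphenoxy]-6-iodo-4-methoxyphenol
Product: 12 2-[2,4-bis(benzyloxy)-6-pentylphenoxy]-6-iodo-4-methoxyphenyl 4-chlorobenzenesulfonate
Conditions: 4-ClC6H4SO2Cl, Et3N, DMAP (cat.), CH2Cl2, 0 °C to rt
Reagents that add atoms: 4-chlorobenzenesulfonyl chloride, O=S(=O)(Cl)c1ccc(Cl)cc1
Why: O-sulfonylation of the phenol with nucleophilic catalysis by DMAP, needed because the hydroxyl is flanked by iodine and the aryloxy group; this sets iodine and the sulfonate leaving group on adjacent carbons C6 and C1.

Step 8
Reactants: 13 pentanal; 14 propane-1,3-dithiol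
Product: 15 2-butyl-1,3-dithiane
Conditions: BF3·OEt2 (cat.), CH2Cl2, 0 °C to rt
Reagents that add atoms: none
Why: Lewis acid catalysed dithioacetalisation of an unhindered aldehyde.

Step 9
Reactants: 12 2-[2,4-bis(benzyloxy)-6-pentylphenoxy]-6-iodo-4-methoxyphenyl 4-chlorobenzenesulfonate; 15 2-butyl-1,3-dithiane; 16 carbon dioxide
Product: 21 2-[2,4-bis(benzyloxy)-6-pentylphenoxy]-6-(2-butyl-1,3-dithian-2-yl)-4-methoxybenzoic acid, via lithiodithiane 17 (not isolated), via arylmagnesium sulfonate 18 (not isolated), via aryne 19 (not isolated), via aryllithium 20 (not isolated)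
Conditions: 15, n-BuLi, THF, −30 °C (gives 17); 12, i-PrMgCl·LiCl (1 equiv), THF, −78 °C; add 17, −78 °C to rt; CO2, −78 °C to rt; aq. HCl
Reagents that add atoms: none
Why: Proposed new method: iodine–magnesium exchange at C6 of 12 at −78 °C gives arylmagnesium 18, which on warming expels the C1 arenesulfonate to form the C1–C6 aryne 19; the tertiary carbanion 17 adds to C6 and the C1 aryllithium 20 is carboxylated by CO2, so the C6–C(dithiane) and C1–CO2H bonds form in one flask. The closest known reaction type is the three-component coupling of a Grignard or organolithium carbon nucleophile with a 3-alkoxyaryne released from a 2-iodoaryl arenesulfonate by i-PrMgCl, with capture of the aryl anion by CO2; new here is a 2-alkyl-2-lithio-1,3-dithiane as the carbanion. It should work because lithiodithianes are strongly nucleophilic but only moderately basic, and the low-lying aryne LUMO accepts even hindered carbanions. The step needs regioselective addition to the unsymmetrical aryne: the C2 aryloxy group withdraws through the σ framework, which makes C6 the more electrophilic terminus and places the developing charge at C1 next to oxygen. The bulky ring A ether also screens C1 from a tertiary nucleophile, so both effects point the same way, and the C4 methoxy group is too remote to override them. No ring is closed and no stereocentre is formed. Keeping i-PrMgCl·LiCl at one equivalent and adding 17 before warming should suppress isopropyl addition to 19 and self-arylation of 18.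

Step 10
Reactants: 21 2-[2,4-bis(benzyloxy)-6-pentylphenoxy]-6-(2-butyl-1,3-dithian-2-yl)-4-methoxybenzoic acid
Product: 22 2-[2,4-bis(benzyloxy)-6-pentylphenoxy]-4-methoxy-6-pentanoylbenzoic acid
Conditions: HgCl2, CaCO3, MeCN/H2O, rt
Reagents that add atoms: water, O
Why: thiophilic metal-assisted dithioacetal hydrolysis; divalent mercury binds sulfur, the C–S bond ionises to a thionium ion that is captured by water or by the neighbouring carboxyl, and CaCO3 buffers the acid released. HgCl2 is too weak an electrophile to mercurate ring A or disturb the benzyl ethers.

Step 11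
Reactants: 22 2-[2,4-bis(benzyloxy)-6-pentylphenoxy]-4-methoxy-6-pentanoylbenzoic acid
Product: 23 2-(2,4-dihydroxy-6-pentylphenoxy)-4-methoxy-6-pentanoylbenzoic acid (target)
Conditions: BCl3, C6HMe5, CH2Cl2, −78 °C; then H2O
Reagents that add atoms: none
Why: Lewis acid cleavage of aryl benzyl ethers; BCl3 activates the ether oxygens and the benzyl cations are taken up by pentamethylbenzene before they can alkylate ring A. The C4 methyl ether has no adjacent carbonyl for chelation and should survive at −78 °C.

## Compound list

1 | olivetol (5-pentylbenzene-1,3-diol) | CCCCCc1cc(O)cc(O)c1 | starting material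
2 | N-[(2,4-dihydroxy-6-pentylphenyl)methylidene]-N-methylmethanaminium chloride | CCCCCc1cc(O)cc(O)c1C=[N+](C)C.[Cl-] | intermediate
3 | 2,4-dihydroxy-6-pentylbenzaldehyde | CCCCCc1cc(O)cc(O)c1C=O | intermediate
4 | 2,4-bis(benzyloxy)-6-pentylbenzaldehyde | CCCCCc1cc(OCc2ccccc2)cc(OCc2ccccc2)c1C=O | intermediate
5 | 2,4-bis(benzyloxy)-6-pentylphenyl formate | CCCCCc1cc(OCc2ccccc2)cc(OCc2ccccc2)c1OC=O | intermediate
6 | 2,4-bis(benzyloxy)-6-pentylphenol | CCCCCc1cc(OCc2ccccc2)cc(OCc2ccccc2)c1O | intermediate
7 | 2-fluoro-4-methoxybenzaldehyde | COc1ccc(C=O)c(F)c1 | starting material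
8 | 2-[2,4-bis(benzyloxy)-6-pentylphenoxy]-4-methoxybenzaldehyde | CCCCCc1cc(OCc2ccccc2)cc(OCc2ccccc2)c1Oc1cc(OC)ccc1C=O | intermediate
9 | 2-[2,4-bis(benzyloxy)-6-pentylphenoxy]-4-methoxyphenyl formate | CCCCCc1cc(OCc2ccccc2)cc(OCc2ccccc2)c1Oc1cc(OC)ccc1OC=O | intermediate
10 | 2-[2,4-bis(benzyloxy)-6-pentylphenoxy]-4-methoxyphenol | CCCCCc1cc(OCc2ccccc2)cc(OCc2ccccc2)c1Oc1cc(OC)ccc1O | intermediate
11 | 2-[2,4-bis(benzyloxy)-6-pentylphenoxy]-6-iodo-4-methoxyphenol | CCCCCc1cc(OCc2ccccc2)cc(OCc2ccccc2)c1Oc1cc(OC)cc(I)c1O | intermediate
12 | 2-[2,4-bis(benzyloxy)-6-pentylphenoxy]-6-iodo-4-methoxyphenyl 4-chlorobenzenesulfonate | CCCCCc1cc(OCc2ccccc2)cc(OCc2ccccc2)c1Oc1cc(OC)cc(I)c1OS(=O)(=O)c1ccc(Cl)cc1 | intermediate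
13 | pentanal | CCCCC=O | starting material
14 | propane-1,3-dithiol | SCCCS | starting material
15 | 2-butyl-1,3-dithiane | CCCCC1SCCCS1 | intermediate
16 | carbon dioxide | O=C=O | starting material
17 | 2-butyl-2-lithio-1,3-dithiane | [Li]C1(CCCC)SCCCS1 | intermediate
18 | {3-[2,4-bis(benzyloxy)-6-pentylphenoxy]-2-[(4-chlorobenzenesulfonyl)oxy]-5-methoxyphenyl}magnesium chloride | CCCCCc1cc(OCc2ccccc2)cc(OCc2ccccc2)c1Oc1cc(OC)cc([Mg]Cl)c1OS(=O)(=O)c1ccc(Cl)cc1 | intermediate
19 | 3-[2,4-bis(benzyloxy)-6-pentylphenoxy]-5-methoxybenzyne (triple bond between C1 and C6 of ring B) | CCCCCc1cc(OCc2ccccc2)cc(OCc2ccccc2)c1OC1=CC(OC)=CC#C1 | intermediate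
20 | {2-[2,4-bis(benzyloxy)-6-pentylphenoxy]-6-(2-butyl-1,3-dithian-2-yl)-4-methoxyphenyl}lithium | CCCCCc1cc(OCc2ccccc2)cc(OCc2ccccc2)c1Oc1cc(OC)cc(C2(CCCC)SCCCS2)c1[Li] | intermediate
21 | 2-[2,4-bis(benzyloxy)-6-pentylphenoxy]-6-(2-butyl-1,3-dithian-2-yl)-4-methoxybenzoic acid | CCCCCc1cc(OCc2ccccc2)cc(OCc2ccccc2)c1Oc1cc(OC)cc(C2(CCCC)SCCCS2)c1C(=O)O | intermediate
22 | 2-[2,4-bis(benzyloxy)-6-pentylphenoxy]-4-methoxy-6-pentanoylbenzoic acid | CCCCCc1cc(OCc2ccccc2)cc(OCc2ccccc2)c1Oc1cc(OC)cc(C(=O)CCCC)c1C(=O)O | intermediate
23 | 2-(2,4-dihydroxy-6-pentylphenoxy)-4-methoxy-6-pentanoylbenzoic acid | CCCCCc1cc(O)cc(O)c1Oc1cc(OC)cc(C(=O)CCCC)c1C(=O)O | target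

## Step count and least certain steps

Total step count: 11. Longest linear sequence: 10 steps (steps 1 to 7, then 9, 10 and 11, from olivetol 1). Step 8 is a one-step side branch.

**Step 9 (key step, proposed new method).**
- What may go wrong: attack of the lithiodithiane at the sulfonate sulfur, or migration of the sulfonyl group, before the aryne is released; proton transfer to the C1 aryl anion before carboxylation; addition of the arylmagnesium species to its own aryne; partial addition with the reverse orientation.
- Fallback (known chemistry, no aryne): it sets out from aldehyde 8. Pinnick oxidation (NaClO2, NaH2PO4, 2-methyl-2-butene, t-BuOH/H2O) would give 2-[2,4-bis(benzyloxy)-6-pentylphenoxy]-4-methoxybenzoic acid F1. Carboxylate-directed ortho-lithiation with s-BuLi and TMEDA in THF at −78 °C would give lithium 2-[2,4-bis(benzyloxy)-6-pentylphenoxy]-6-lithio-4-methoxybenzoate F2, metalated at the only free position ortho to the carboxylate. Acylation of F2 with N-methoxy-N-methylpentanamide and acidic work-up returns to the route at keto acid 22.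

**Step 4.**
- What may go wrong: slow substitution, because the nucleophile is di-ortho-substituted and the para methoxy group weakens the activation by the formyl group; oxidative decomposition of the electron-rich phenoxide at the temperature needed.
- Fallback: copper-catalysed Ullmann ether synthesis, setting out from phenol 6 with purchased 2-bromo-4-methoxybenzaldehyde (CuI, picolinic acid, K3PO4, DMSO, 90 °C). It returns directly at aldehyde 8 and makes no compound outside the list (F0).

**Step 6.**
- What may go wrong: iodination through the neutral phenol instead of the phenoxide, which would send iodine to ring A or to C5 of ring B; oxidation of the para-alkoxyphenol.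
- Fallback: directed ortho-metalation, setting out from phenol 10. Carbamoylation (ClCONEt2, K2CO3, MeCN) would give 2-[2,4-bis(benzyloxy)-6-pentylphenoxy]-4-methoxyphenyl N,N-diethylcarbamate F3. Lithiation ortho to the carbamate with s-BuLi and TMEDA in THF at −78 °C and quenching with I2 would give 2-[2,4-bis(benzyloxy)-6-pentylphenoxy]-6-iodo-4-methoxyphenyl N,N-diethylcarbamate F4. Cleavage with NaOH in ethanol at reflux returns to the route at iodophenol 11.

**Step 10.**
- What may go wrong: incomplete hydrolysis, because the dithiane carbon is shielded by ring B and the carboxyl group; slow attack of the mercury salt on the electron-rich ring A.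
- Fallback: oxidation then hydrolysis, setting out from 21. NaIO4 in aqueous methanol at 0 °C would give 2-[2,4-bis(benzyloxy)-6-pentylphenoxy]-6-(2-butyl-1-oxo-1,3-dithian-2-yl)-4-methoxybenzoic acid F5 as a mixture of diastereomers. Dilute HCl in aqueous THF hydrolyses this monosulfoxide and returns to the route at keto acid 22.

**Step 11.**
- What may go wrong: Friedel–Crafts benzylation of the newly freed, very electron-rich ring A if the scavenger is outcompeted; partial cleavage of the methyl ether on warming; closure of the seven-membered lactone between the C1 carboxyl and the ring A 2-hydroxyl.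
- Fallback: hydrogenolysis, setting out from 22 (H2, Pd/C, ethyl acetate, rt) after careful removal of sulfur and mercury residues. It returns directly at target 23 and makes no compound outside the list (F0).

## Further compounds

F1 | step 9 | 2-[2,4-bis(benzyloxy)-6-pentylphenoxy]-4-methoxybenzoic acid | CCCCCc1cc(OCc2ccccc2)cc(OCc2ccccc2)c1Oc1cc(OC)ccc1C(=O)O
F2 | step 9 | lithium 2-[2,4-bis(benzyloxy)-6-pentylphenoxy]-6-lithio-4-methoxybenzoate | CCCCCc1cc(OCc2ccccc2)cc(OCc2ccccc2)c1Oc1cc(OC)cc([Li])c1C(=O)O[Li]
F0 | step 4 | none | none
F3 | step 6 | 2-[2,4-bis(benzyloxy)-6-pentylphenoxy]-4-methoxyphenyl N,N-diethylcarbamate | CCCCCc1cc(OCc2ccccc2)cc(OCc2ccccc2)c1Oc1cc(OC)ccc1OC(=O)N(CC)CC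
F4 | step 6 | 2-[2,4-bis(benzyloxy)-6-pentylphenoxy]-6-iodo-4-methoxyphenyl N,N-diethylcarbamate | CCCCCc1cc(OCc2ccccc2)cc(OCc2ccccc2)c1Oc1cc(OC)cc(I)c1OC(=O)N(CC)CC
F5 | step 10 | 2-[2,4-bis(benzyloxy)-6-pentylphenoxy]-6-(2-butyl-1-oxo-1,3-dithian-2-yl)-4-methoxybenzoic acid (mixture of diastereomers) | CCCCCc1cc(OCc2ccccc2)cc(OCc2ccccc2)c1Oc1cc(OC)cc(C2(CCCC)SCCCS2=O)c1C(=O)O
F0 | step 11 | none | none
A1 | alternative 1 | racemic 2-{[1-(methoxycarbonyl)-2,4-dioxo-6-pentylcyclohex-5-en-1-yl]oxy}-4-methoxy-6-pentanoylbenzoic acid | CCCCCC1=CC(=O)CC(=O)C1(C(=O)OC)Oc1cc(OC)cc(C(=O)CCCC)c1C(=O)O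
A2 | alternative 1 | dimethyl 2-(2-carboxy-5-methoxy-3-pentanoylphenoxy)propanedioate | COC(=O)C(Oc1cc(OC)cc(C(=O)CCCC)c1C(=O)O)C(=O)OC
A3 | alternative 1 | non-3-yn-2-one | CC(=O)C#CCCCCC
A4 | alternative 2 | racemic 7-[2,4-bis(benzyloxy)-6-pentylphenoxy]-3-butyl-5-methoxy-2-benzofuran-1(3H)-one | CCCCCc1cc(OCc2ccccc2)cc(OCc2ccccc2)c1Oc1cc(OC)cc2c1C(=O)OC2CCCC
A5 | alternative 2 | racemic hept-1-yn-3-yl 3-[2,4-bis(benzyloxy)-6-pentylphenoxy]prop-2-ynoate | CCCCCc1cc(OCc2ccccc2)cc(OCc2ccccc2)c1OC#CC(=O)OC(CCCC)C#C
A6 | alternative 2 | methoxyethyne | COC#C
A7 | alternative 3 | methyl 2-[2-hydroxy-6-pentyl-4-(triisopropylsilyloxy)phenoxy]-4-methoxy-6-pentanoylbenzoate | CCCCCc1cc(O[Si](C(C)C)(C(C)C)C(C)C)cc(O)c1Oc1cc(OC)cc(C(=O)CCCC)c1C(=O)OC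
A8 | alternative 3 | racemic methyl 4-methoxy-2-[(4-oxo-2-pentylcyclobut-2-en-1-yl)oxy]-6-pentanoylbenzoate | CCCCCC1=CC(=O)C1Oc1cc(OC)cc(C(=O)CCCC)c1C(=O)OC
A9 | alternative 3 | (triisopropylsilyloxy)ethyne | C#CO[Si](C(C)C)(C(C)C)C(C)C
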